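**Retrosynthetic overview**

1. The target is reached by global desilylation of a tris-silylated flavone. That flavone comes from a Negishi coupling between C2 of a zincated 5,7-bis(silyloxy)chromone and the aryl bromide carbon (C5) of a bromo-dihydrobenzofuranol; the chromone bicycle is bought in intact.
2. The dihydrobenzofuranol comes from a Nozaki–Hiyama–Kishi closure. The feature used: carbinol carbon C3'' is bonded to arene carbon C3a, which is ortho to C7a–O1'', and O1'' carries C2''. An aryl–metal at C3a (from an iodide) therefore reaches an aldehyde carbon hanging on C2'' of the O1''–C2'' ether and closes the five-membered ring O1''–C2''–C3''–C3a–C7a.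
3. The iodoaryl aldehyde comes from an aryl glycerate ether: ester to CMe2OH with MeMgBr, silylation, then oxidation of the primary silyl ether. The aryl ether bond is made by Mitsunobu inversion at the unhindered α-carbon of a D-glycerate, before the gem-dimethyl carbinol exists, so C2'' comes from the chiral pool.
4. The phenol comes from ortho C-prenylation of 4-bromo-2-iodophenol: iodine marks C3a, bromine marks the later aryl–chromone bond.
5. Ring order: the benzene ring and the chromone are purchased; the dihydrofuran ring (step 7) is the only ring built.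

Key step: step 7

Remark: O1'', C2'', C3'', C3a and C7a denote the dihydrofuran ring atoms of the target; 4-bromo-2-iodophenol, methyl (R)-glycerate and 5,7-dihydroxychromone are taken as catalogue compounds, and the C3'' hydroxyl is carried unprotected through the coupling because organozinc halides are protonated only slowly by alcohols.

**Step 1**
Reactants: 1 4-bromo-2-iodophenol; 2 prenyl bromide (1-bromo-3-methylbut-2-ene)
Product: 3 4-bromo-2-iodo-6-(3-methylbut-2-en-1-yl)phenol
Conditions: NaH, toluene, 0 °C → rt; then 2, rt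
Reagents that add atoms: none
Why: The sodium phenoxide reacts in toluene as a tight ion pair, so the allylic bromide is delivered to the ring carbon ortho to oxygen (phenoxide ortho C-alkylation, SN2 at the primary carbon, linear prenyl group); C6 is the only open ortho position, C4 is blocked by bromine, and neither halogen reacts.

**Step 2**
Reactants: 4 methyl (R)-glycerate
Product: 5 methyl (2R)-2-hydroxy-3-[(triethylsilyl)oxy]propanoate
Conditions: TESCl (1.05 equiv), imidazole, CH2Cl2, −20 → 0 °C
Reagents that add atoms: chlorotriethylsilane (TESCl), CC[Si](CC)(CC)Cl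
Why: Selective silylation of the primary hydroxyl of a 1,2-diol, since the secondary α-hydroxy ester oxygen is more hindered and less nucleophilic; the stereocentre is not involved.

**Step 3**
Reactants: 3 4-bromo-2-iodo-6-(3-methylbut-2-en-1-yl)phenol; 5 methyl (2R)-2-hydroxy-3-[(triethylsilyl)oxy]propanoate
Product: 6 methyl (2S)-2-[4-bromo-2-iodo-6-(3-methylbut-2-en-1-yl)phenoxy]-3-[(triethylsilyl)oxy]propanoate
Conditions: PPh3, DIAD, THF, 0 °C → rt
Reagents that add atoms: none
Why: Mitsunobu etherification, in which the acidic dihalophenol protonates the betaine and its phenoxide displaces the oxyphosphonium at the unhindered α-carbon by SN2, inverting (R) to (S), the configuration required for C2''.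

**Step 4**
Reactants: 6 methyl (2S)-2-[4-bromo-2-iodo-6-(3-methylbut-2-en-1-yl)phenoxy]-3-[(triethylsilyl)oxy]propanoate
Product: 8 (3S)-3-[4-bromo-2-iodo-6-(3-methylbut-2-en-1-yl)phenoxy]-2-methyl-4-[(triethylsilyl)oxy]butan-2-ol, via methyl ketone 7 (not isolated)
Conditions: MeMgBr (3.5 equiv), THF, −40 → 0 °C
Reagents that add atoms: methylmagnesium bromide, C[Mg]Br
Why: Double Grignard addition to the ester through the methyl ketone should give the dimethyl carbinol; addition to the chelating α-aryloxy ester outruns enolisation so the stereocentre holds, and MeMgBr does not exchange with the aryl iodide or bromide at or below 0 °C.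

**Step 5**
Reactants: 8 (3S)-3-[4-bromo-2-iodo-6-(3-methylbut-2-en-1-yl)phenoxy]-2-methyl-4-[(triethylsilyl)oxy]butan-2-ol
Product: 9 5-bromo-1-iodo-3-(3-methylbut-2-en-1-yl)-2-{[(2S)-3-methyl-1,3-bis(triethylsilyloxy)butan-2-yl]oxy}benzene
Conditions: TESOTf, 2,6-lutidine, CH2Cl2, −78 → 0 °C
Reagents that add atoms: triethylsilyl trifluoromethanesulfonate (TESOTf), CC[Si](CC)(CC)OS(=O)(=O)C(F)(F)F
Why: Silyl triflate silylation of the hindered tertiary alcohol under lutidine buffering, which leaves the primary silyl ether, the prenyl alkene and the stereocentre untouched.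

**Step 6**
Reactants: 9 5-bromo-1-iodo-3-(3-methylbut-2-en-1-yl)-2-{[(2S)-3-methyl-1,3-bis(triethylsilyloxy)butan-2-yl]oxy}benzene
Product: 10 (2R)-2-[4-bromo-2-iodo-6-(3-methylbut-2-en-1-yl)phenoxy]-3-methyl-3-[(triethylsilyl)oxy]butanal
Conditions: (COCl)2, DMSO, CH2Cl2, −78 → −40 °C; then i-Pr2NEt, −78 → 0 °C; used crude
Reagents that add atoms: none
Why: Swern conditions cleave a primary triethylsilyl ether and oxidise it directly to the aldehyde (oxidative desilylation), while the hindered tertiary triethylsilyl ether is inert; the hindered amine and low temperature protect the α-aryloxy stereocentre from enolisation.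

**Step 7**
Reactants: 10 (2R)-2-[4-bromo-2-iodo-6-(3-methylbut-2-en-1-yl)phenoxy]-3-methyl-3-[(triethylsilyl)oxy]butanal
Product: 12 (2S,3S)-5-bromo-7-(3-methylbut-2-en-1-yl)-2-{2-[(triethylsilyl)oxy]propan-2-yl}-2,3-dihydro-1-benzofuran-3-ol, via arylchromium dichloride 11 (not isolated)
Conditions: CrCl2 (6 equiv), NiCl2 (5 mol %), degassed DMF, 0.01 M, 25 °C; then H2O
Reagents that add atoms: none
Why: Zerovalent nickel, formed from NiCl2 by divalent chromium, inserts into the C–I bond, the aryl group passes to trivalent chromium, and the arylchromium adds to the tethered aldehyde to make the C3a–C3'' bond, after which hydrolysis of the chromium alkoxide frees the carbinol. The closest known reaction is the intramolecular Nozaki–Hiyama–Kishi coupling of an aryl iodide with an aldehyde. The dihydrofuran ring (O1''–C2''–C3''–C3a–C7a) closes 5-exo-trig on the carbonyl carbon. The new stereocentre C3'' is set by 1,2-induction from C2'': in the compact cyclic transition state the chromium-bound carbonyl oxygen turns to the ring face away from the bulky silyloxyisopropyl group and leaves the small aldehyde hydrogen beside it, which should give the trans (2S,3S) alcohol. The step needs insertion at C–I and not at C–Br, secured by the weaker C–I bond and the low nickel loading at room temperature. It also needs the α-aryloxy aldehyde to keep its configuration, secured by the non-basic organochromium reagent and by the fully substituted neighbouring carbon that shields the α-hydrogen; the prenyl alkene is remote from the metal.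

**Step 8**
Reactants: 13 5,7-dihydroxy-4H-chromen-4-one (5,7-dihydroxychromone)
Product: 14 5,7-bis[(tert-butyldimethylsilyl)oxy]-4H-chromen-4-one
Conditions: TBSOTf (2.3 equiv), Et3N, CH2Cl2, 0 °C → rt; aq. NaHCO3
Reagents that add atoms: tert-butyldimethylsilyl trifluoromethanesulfonate (TBSOTf), CC(C)(C)[Si](C)(C)OS(=O)(=O)C(F)(F)F
Why: Silyl triflate with amine base silylates both phenols, including the hydrogen-bonded 5-hydroxyl that resists silyl chlorides, and any 4-silyloxybenzopyrylium formed at the carbonyl reverts to the chromone on aqueous work-up.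

**Step 9**
Reactants: 14 5,7-bis[(tert-butyldimethylsilyl)oxy]-4H-chromen-4-one; 12 (2S,3S)-5-bromo-7-(3-methylbut-2-en-1-yl)-2-{2-[(triethylsilyl)oxy]propan-2-yl}-2,3-dihydro-1-benzofuran-3-ol
Product: 16 5,7-bis[(tert-butyldimethylsilyl)oxy]-2-[(2S,3S)-3-hydroxy-7-(3-methylbut-2-en-1-yl)-2-{2-[(triethylsilyl)oxy]propan-2-yl}-2,3-dihydro-1-benzofuran-5-yl]-4H-chromen-4-one, via chromon-2-ylzinc chloride 15 (not isolated)
Conditions: 14 (2 equiv), TMPZnCl·LiCl (2,2,6,6-tetramethylpiperidinylzinc chloride–lithium chloride), THF, 25 °C; then 12, Pd(OAc)2 (4 mol %), SPhos (8 mol %), 50 °C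
Reagents that add atoms: none
Why: The hindered zinc amide removes the most acidic ring hydrogen, at C2 beside the ring oxygen (C2 zincation of chromones), and the alkenylzinc chloride then undergoes Negishi coupling with the electron-rich aryl bromide; the neutral, non-aqueous conditions tolerate the free benzylic hydroxyl and leave the three silyl ethers, the prenyl group and both stereocentres untouched.

**Step 10**
Reactants: 16 5,7-bis[(tert-butyldimethylsilyl)oxy]-2-[(2S,3S)-3-hydroxy-7-(3-methylbut-2-en-1-yl)-2-{2-[(triethylsilyl)oxy]propan-2-yl}-2,3-dihydro-1-benzofuran-5-yl]-4H-chromen-4-one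
Product: 17 5,7-dihydroxy-2-[(2S,3S)-3-hydroxy-2-(2-hydroxypropan-2-yl)-7-(3-methylbut-2-en-1-yl)-2,3-dihydro-1-benzofuran-5-yl]-4H-chromen-4-one (CNP0172554.1)
Conditions: TBAF, AcOH (1:1, excess), THF, 0 °C → rt
Reagents that add atoms: none
Why: Fluoride-mediated desilylation removes the two aryl silyl ethers and the tertiary triethylsilyl ether in one operation, and acetic acid buffering keeps the medium near neutral so the benzylic C3'' carbinol (prone to acid-promoted dehydration to the benzofuran) and both stereocentres are preserved.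

**Compound list**

1 | 4-bromo-2-iodophenol | Oc1ccc(Br)cc1I | starting material
2 | prenyl bromide (1-bromo-3-methylbut-2-ene) | CC(C)=CCBr | starting material
3 | 4-bromo-2-iodo-6-(3-methylbut-2-en-1-yl)phenol | CC(C)=CCc1cc(Br)cc(I)c1O | intermediate
4 | methyl (R)-glycerate (methyl (2R)-2,3-dihydroxypropanoate) | COC(=O)[C@H](O)CO | starting material
5 | methyl (2R)-2-hydroxy-3-[(triethylsilyl)oxy]propanoate | COC(=O)[C@H](O)CO[Si](CC)(CC)CC | intermediate
6 | methyl (2S)-2-[4-bromo-2-iodo-6-(3-methylbut-2-en-1-yl)phenoxy]-3-[(triethylsilyl)oxy]propanoate | CC(C)=CCc1cc(Br)cc(I)c1O[C@H](C(=O)OC)CO[Si](CC)(CC)CC | intermediate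
7 | (3S)-3-[4-bromo-2-iodo-6-(3-methylbut-2-en-1-yl)phenoxy]-4-[(triethylsilyl)oxy]butan-2-one (formed in the flask) | CC(C)=CCc1cc(Br)cc(I)c1O[C@H](C(C)=O)CO[Si](CC)(CC)CC | intermediate
8 | (3S)-3-[4-bromo-2-iodo-6-(3-methylbut-2-en-1-yl)phenoxy]-2-methyl-4-[(triethylsilyl)oxy]butan-2-ol | CC(C)=CCc1cc(Br)cc(I)c1O[C@H](C(C)(C)O)CO[Si](CC)(CC)CC | intermediate
9 | 5-bromo-1-iodo-3-(3-methylbut-2-en-1-yl)-2-{[(2S)-3-methyl-1,3-bis(triethylsilyloxy)butan-2-yl]oxy}benzene | CC(C)=CCc1cc(Br)cc(I)c1O[C@H](C(C)(C)O[Si](CC)(CC)CC)CO[Si](CC)(CC)CC | intermediate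
10 | (2R)-2-[4-bromo-2-iodo-6-(3-methylbut-2-en-1-yl)phenoxy]-3-methyl-3-[(triethylsilyl)oxy]butanal | CC(C)=CCc1cc(Br)cc(I)c1O[C@H](C(C)(C)O[Si](CC)(CC)CC)C=O | intermediate
11 | {5-bromo-3-(3-methylbut-2-en-1-yl)-2-[((2R)-3-methyl-1-oxo-3-(triethylsilyloxy)butan-2-yl)oxy]phenyl}chromium dichloride (formed in the flask) | CC(C)=CCc1cc(Br)cc([Cr](Cl)Cl)c1O[C@H](C(C)(C)O[Si](CC)(CC)CC)C=O | intermediate
12 | (2S,3S)-5-bromo-7-(3-methylbut-2-en-1-yl)-2-{2-[(triethylsilyl)oxy]propan-2-yl}-2,3-dihydro-1-benzofuran-3-ol | CC(C)=CCc1cc(Br)cc2c1O[C@H](C(C)(C)O[Si](CC)(CC)CC)[C@H]2O | intermediate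
13 | 5,7-dihydroxy-4H-chromen-4-one | O=c1ccoc2cc(O)cc(O)c12 | starting material
14 | 5,7-bis[(tert-butyldimethylsilyl)oxy]-4H-chromen-4-one | O=c1ccoc2cc(O[Si](C)(C)C(C)(C)C)cc(O[Si](C)(C)C(C)(C)C)c12 | intermediate
15 | {5,7-bis[(tert-butyldimethylsilyl)oxy]-4-oxo-4H-chromen-2-yl}zinc chloride (formed in the flask) | O=c1cc([Zn]Cl)oc2cc(O[Si](C)(C)C(C)(C)C)cc(O[Si](C)(C)C(C)(C)C)c12 | intermediate
16 | 5,7-bis[(tert-butyldimethylsilyl)oxy]-2-[(2S,3S)-3-hydroxy-7-(3-methylbut-2-en-1-yl)-2-{2-[(triethylsilyl)oxy]propan-2-yl}-2,3-dihydro-1-benzofuran-5-yl]-4H-chromen-4-one | CC(C)=CCc1cc(-c2cc(=O)c3c(O[Si](C)(C)C(C)(C)C)cc(O[Si](C)(C)C(C)(C)C)cc3o2)cc2c1O[C@H](C(C)(C)O[Si](CC)(CC)CC)[C@H]2O | intermediate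
17 | 5,7-dihydroxy-2-[(2S,3S)-3-hydroxy-2-(2-hydroxypropan-2-yl)-7-(3-methylbut-2-en-1-yl)-2,3-dihydro-1-benzofuran-5-yl]-4H-chromen-4-one | CC(C)=CCc1cc(-c2cc(=O)c3c(O)cc(O)cc3o2)cc2c1O[C@H](C(C)(C)O)[C@H]2O | target

**Step count**

Total steps: 10. Longest linear sequence: 8 steps (step 1 or 2, then 3, 4, 5, 6, 7, 9, 10).

**Steps most likely to fail**

Step 7. The addition of the arylchromium to the aldehyde may show poor facial selectivity, so that the cis carbinol forms beside the trans one. The fallback corrects the configuration after ring closure instead of relying on substrate control. It sets out from 10: the closure is run as in step 7, and the cis alcohol (2S,3R)-5-bromo-7-(3-methylbut-2-en-1-yl)-2-{2-[(triethylsilyl)oxy]propan-2-yl}-2,3-dihydro-1-benzofuran-3-ol F1 is separated. It is esterified with inversion under Mitsunobu conditions (4-nitrobenzoic acid, PPh3, DIAD, toluene, 0 °C → rt); the carboxylate enters on the face away from the silyloxyisopropyl group and gives (2S,3S)-5-bromo-7-(3-methylbut-2-en-1-yl)-2-{2-[(triethylsilyl)oxy]propan-2-yl}-2,3-dihydro-1-benzofuran-3-yl 4-nitrobenzoate F2. Methanolysis (K2CO3, MeOH, 0 °C) returns to the route at 12.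

Step 9. Zincation of the bis-silylated chromone may be incomplete or misdirected, or the zinc reagent may be protonated by the free hydroxyl before transmetallation. The fallback reverses the polarity of the coupling and sets out from 12 and 14. Miyaura borylation of 12 (B2pin2, Pd(dppf)Cl2, KOAc, dioxane, 85 °C) should give (2S,3S)-7-(3-methylbut-2-en-1-yl)-5-(4,4,5,5-tetramethyl-1,3,2-dioxaborolan-2-yl)-2-{2-[(triethylsilyl)oxy]propan-2-yl}-2,3-dihydro-1-benzofuran-3-ol F3. Separately, 14 is lithiated at C2 with LiTMP (lithium 2,2,6,6-tetramethylpiperidide) in THF at −78 °C and quenched with I2 to give 5,7-bis[(tert-butyldimethylsilyl)oxy]-2-iodo-4H-chromen-4-one F4. Suzuki–Miyaura coupling of F3 with F4 (Pd(dppf)Cl2, K3PO4, dioxane with a little water, 60 °C) returns to the route at 16. Any loss of aryl silyl groups under the basic conditions is harmless, because step 10 removes them all.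

Step 1. O-alkylation may compete with ortho C-alkylation of the phenoxide, and the ortho-prenylphenol may cyclise to a chroman if the work-up turns acidic. The fallback builds the side chain by sigmatropic rearrangement and olefin metathesis and sets out from 1. O-allylation (allyl bromide, K2CO3, acetone, reflux) gives allyl 4-bromo-2-iodophenyl ether F5. Claisen rearrangement (N,N-diethylaniline, 190 °C) moves the allyl group to the only free ortho carbon and gives 2-allyl-4-bromo-6-iodophenol F6. Cross-metathesis with excess 2-methyl-2-butene (second-generation Grubbs catalyst, (H2IMes)(PCy3)Cl2Ru=CHPh, CH2Cl2, 40 °C) returns to the route at 3.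

**Further compounds**

F1 | step 7 | (2S,3R)-5-bromo-7-(3-methylbut-2-en-1-yl)-2-{2-[(triethylsilyl)oxy]propan-2-yl}-2,3-dihydro-1-benzofuran-3-ol | CC(C)=CCc1cc(Br)cc2c1O[C@H](C(C)(C)O[Si](CC)(CC)CC)[C@@H]2O
F2 | step 7 | (2S,3S)-5-bromo-7-(3-methylbut-2-en-1-yl)-2-{2-[(triethylsilyl)oxy]propan-2-yl}-2,3-dihydro-1-benzofuran-3-yl 4-nitrobenzoate | CC(C)=CCc1cc(Br)cc2c1O[C@H](C(C)(C)O[Si](CC)(CC)CC)[C@H]2OC(=O)c1ccc(cc1)[N+](=O)[O-]
F3 | step 9 | (2S,3S)-7-(3-methylbut-2-en-1-yl)-5-(4,4,5,5-tetramethyl-1,3,2-dioxaborolan-2-yl)-2-{2-[(triethylsilyl)oxy]propan-2-yl}-2,3-dihydro-1-benzofuran-3-ol | CC(C)=CCc1cc(B3OC(C)(C)C(C)(C)O3)cc2c1O[C@H](C(C)(C)O[Si](CC)(CC)CC)[C@H]2O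
F4 | step 9 | 5,7-bis[(tert-butyldimethylsilyl)oxy]-2-iodo-4H-chromen-4-one | O=c1cc(I)oc2cc(O[Si](C)(C)C(C)(C)C)cc(O[Si](C)(C)C(C)(C)C)c12
F5 | step 1 | allyl 4-bromo-2-iodophenyl ether | C=CCOc1ccc(Br)cc1I
F6 | step 1 | 2-allyl-4-bromo-6-iodophenol | C=CCc1cc(Br)cc(I)c1O
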